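**Strategy.** The trimer is cut at its two C15–O ester bonds and three C11–O–C1′ ether bonds into three identical 15-oxygenated albicanol units and three units of natural isocitric acid. Each drimane unit rests on one intramolecular Diels–Alder reaction that exploits the trans ring-fusion bond C5–C10 lying next to quaternary C4: the cycloaddition forms C5–C10 and C8–C9, closing ring B (atoms C5 to C10) directly and ring A through the C1–C4 tether, and sets C5, C9 and C10. Its precursor is an acyclic (2E,8E)-trienoate whose only stereocentre, C4 (CH3 and CH2OSi), comes from an enzymatically desymmetrised methylmalonate.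

Key step: step 10

Remark on names: the terpenoid units are numbered as drimanes with C11 on C9, C12 the exocyclic methylene carbon on C8 and C15 the oxygenated carbon on C4. C1′ is the isocitrate carbon bearing the ether oxygen and C2′ the one bearing the central carboxyl. "TBSO-albicanyl" means (4R,5R,9S,10S)-15-[tert-butyl(dimethyl)silyl]oxydrim-8(12)-en-11-yl and "HO-albicanyl" its 15-hydroxy analogue. Unit A carries the isocitrate with the free central acid, unit B is the middle unit, unit C has the free C15–OH.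

Assumption: the esterase is taken to give the (R)-half-ester in step 2, as with long-chain 2-alkyl-2-methylmalonates. If the (S)-acid forms, the two carboxyl groups are elaborated in the opposite order (acid to CH2OSi, ester to the diene) and the route reaches the same dienyl ketone of step 8.

Assumption: (2R,3S)-isocitric acid is the commercial fermentation product, also sold as its monopotassium salt, from which the acid is freed on an acidic resin.

**Step 1**
Reactants: 1 dimethyl methylmalonate; 2 2-(3-chloropropyl)-2-methyl-1,3-dioxolane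
Product: 3 dimethyl 2-methyl-2-[3-(2-methyl-1,3-dioxolan-2-yl)propyl]propanedioate
Conditions: NaH, DMF, 0 °C; then 2, NaI (cat.), 80 °C
Reagents that add atoms: none
Why: Malonate alkylation (SN2 of the sodium enolate on the primary chloride, assisted by iodide exchange); no stereocentre is formed.

**Step 2**
Reactants: 3 dimethyl 2-methyl-2-[3-(2-methyl-1,3-dioxolan-2-yl)propyl]propanedioate
Product: 4 (2R)-2-(methoxycarbonyl)-2-methyl-5-(2-methyl-1,3-dioxolan-2-yl)pentanoic acid
Conditions: pig liver esterase, phosphate buffer pH 7.5, 25 °C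
Reagents that add atoms: water (O)
Why: Enzymatic desymmetrisation of a prochiral 2,2-disubstituted malonate, in which hydrolysis of one enantiotopic ester creates the quaternary stereocentre (future C4); optical purity would be raised by crystallising a salt with a chiral amine.

**Step 3**
Reactants: 4 (2R)-2-(methoxycarbonyl)-2-methyl-5-(2-methyl-1,3-dioxolan-2-yl)pentanoic acid
Product: 5 methyl (2R)-2-(hydroxymethyl)-2-methyl-5-(2-methyl-1,3-dioxolan-2-yl)pentanoate
Conditions: BH3·SMe2, THF, 0 °C → rt; MeOH quench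
Reagents that add atoms: none
Why: Chemoselective borane reduction of the carboxylic acid (through the acyloxyborane) in the presence of the methyl ester and the ketal; the quaternary centre is untouched.

**Step 4**
Reactants: 5 methyl (2R)-2-(hydroxymethyl)-2-methyl-5-(2-methyl-1,3-dioxolan-2-yl)pentanoate
Product: 6 methyl (2R)-2-formyl-2-methyl-5-(2-methyl-1,3-dioxolan-2-yl)pentanoate
Conditions: Dess–Martin periodinane, pyridine, CH2Cl2, 0 °C → rt
Reagents that add atoms: none
Why: Dess–Martin oxidation of the neopentyl alcohol to an aldehyde that has no α-hydrogen and so cannot epimerise.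

**Step 5**
Reactants: 6 methyl (2R)-2-formyl-2-methyl-5-(2-methyl-1,3-dioxolan-2-yl)pentanoate; 7 diethyl allylphosphonate
Product: 8 methyl (2R,3E)-2-methyl-2-[3-(2-methyl-1,3-dioxolan-2-yl)propyl]hexa-3,5-dienoate
Conditions: 7, n-BuLi, THF, −78 °C; then 6; HMPA, −78 °C → rt
Reagents that add atoms: none
Why: Horner–Wadsworth–Emmons olefination with the lithiated allylic phosphonate (α-attack on the aldehyde, then loss of phosphate on warming) should give the (E)-1,3-diene (C5=C6–C7=C8), the hindered ester being left alone at low temperature.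

**Step 6**
Reactants: 8 methyl (2R,3E)-2-methyl-2-[3-(2-methyl-1,3-dioxolan-2-yl)propyl]hexa-3,5-dienoate
Product: 9 (2R,3E)-2-methyl-2-[3-(2-methyl-1,3-dioxolan-2-yl)propyl]hexa-3,5-dien-1-ol
Conditions: i-Bu2AlH (2.5 equiv), CH2Cl2, −78 → 0 °C
Reagents that add atoms: none
Why: Hydride reduction of the ester to the primary alcohol (future C15–OH); diene and ketal are inert to the aluminium hydride.

**Step 7**
Reactants: 9 (2R,3E)-2-methyl-2-[3-(2-methyl-1,3-dioxolan-2-yl)propyl]hexa-3,5-dien-1-ol
Product: 10 tert-butyl(dimethyl){[(2R,3E)-2-methyl-2-[3-(2-methyl-1,3-dioxolan-2-yl)propyl]hexa-3,5-dien-1-yl]oxy}silane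
Conditions: TBSCl, imidazole, DMF, rt
Reagents that add atoms: tert-butyldimethylsilyl chloride (CC(C)(C)[Si](C)(C)Cl)
Why: Imidazole-promoted silylation of the primary neopentyl alcohol.

**Step 8**
Reactants: 10 tert-butyl(dimethyl){[(2R,3E)-2-methyl-2-[3-(2-methyl-1,3-dioxolan-2-yl)propyl]hexa-3,5-dien-1-yl]oxy}silane
Product: 11 (6R,7E)-6-{[tert-butyl(dimethyl)silyl]oxymethyl}-6-methyldeca-7,9-dien-2-one
Conditions: PPTS (cat.), acetone/H2O (9:1), 50 °C
Reagents that add atoms: water (O)
Why: Mild acid-catalysed ketal hydrolysis releases the methyl ketone while the primary silyl ether and the diene survive pyridinium catalysis.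

**Step 9**
Reactants: 11 (6R,7E)-6-{[tert-butyl(dimethyl)silyl]oxymethyl}-6-methyldeca-7,9-dien-2-one; 12 trimethyl phosphonoacetate
Product: 13 methyl (2E,7R,8E)-7-{[tert-butyl(dimethyl)silyl]oxymethyl}-3,7-dimethylundeca-2,8,10-trienoate
Conditions: 12, NaH, THF, 0 °C; then 11, 0 → 50 °C; chromatography
Reagents that add atoms: none
Why: Horner–Wadsworth–Emmons olefination of the methyl ketone gives the trisubstituted enoate C9=C10, the (2E) isomer being expected to predominate and the minor (2Z) isomer being removed by chromatography.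

**Step 10**
Reactants: 13 methyl (2E,7R,8E)-7-{[tert-butyl(dimethyl)silyl]oxymethyl}-3,7-dimethylundeca-2,8,10-trienoate
Product: 14 methyl (4R,5R,9S,10S)-15-[tert-butyl(dimethyl)silyl]oxy-12-nordrim-6-en-11-oate (trans-fused octalin; 4β-CH3, 4α-CH2OSi, 5α-H, 9α-H, 9β-CO2Me, 10β-CH3)
Conditions: Et2AlCl (1.5 equiv), CH2Cl2, −20 °C → rt
Reagents that add atoms: none
Why: Coordination of Et2AlCl to the ester carbonyl lowers the enoate LUMO, and the (E)-diene C5=C6–C7=C8 adds suprafacially to C9=C10 in a concerted, asynchronous [4+2] cycloaddition that forms C5–C10 and C8–C9; the closest known reaction type is the Lewis-acid-catalysed type 1 intramolecular Diels–Alder cyclisation of deca-1,7,9-trienoate esters, which gives trans-octalins bearing a methyl group at the ring fusion. Ring B (C5–C10) is closed by the cycloaddition itself, and ring A (C10, C1–C5) through the four-carbon tether C1–C4, which adopts a chair in the transition state. The trans relation of C5–H and C10–CH3 follows from the endo placement of the ester (tether exo), the cis relation of C10–CH3 and C9–CO2Me from the (E)-geometry of the enoate, and the absolute sense from C4, whose silyloxymethyl group should take the equatorial site of the tether chair so that only the methyl group is syn-axial to the developing C10 methyl. The step needs endo selectivity, which the Lewis acid and the (E)-enoate secure, and π-facial selectivity, which rests only on the modest size difference of the two C4 substituents and is therefore where the route carries its risk; a diastereomeric adduct would be separated here.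

**Step 11**
Reactants: 14 methyl (4R,5R,9S,10S)-15-[tert-butyl(dimethyl)silyl]oxy-12-nordrim-6-en-11-oate
Product: 15 methyl (4R,5R,9R,10S)-15-[tert-butyl(dimethyl)silyl]oxy-8-oxo-12-nordrim-6-en-11-oate
Conditions: Rh2(C6H10NO)4 (dirhodium tetrakis(caprolactamate), 1 mol %), t-BuOOH (70 % aq., 5 equiv), K2CO3 (0.5 equiv), CH2Cl2, rt
Reagents that add atoms: tert-butyl hydroperoxide (CC(C)(C)OO)
Why: Dirhodium-catalysed allylic oxidation, in which the tert-butylperoxyl radical abstracts hydrogen from C8, the only allylic methylene (C5–H is shielded by C4 and C10), and the mixed peroxide formed at the less hindered terminus C8 collapses to the C8 ketone; C9, now between two carbonyl groups, keeps its equatorial ester.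

**Step 12**
Reactants: 15 methyl (4R,5R,9R,10S)-15-[tert-butyl(dimethyl)silyl]oxy-8-oxo-12-nordrim-6-en-11-oate
Product: 16 methyl (4R,5R,9R,10S)-15-[tert-butyl(dimethyl)silyl]oxy-8-oxo-12-nordriman-11-oate
Conditions: H2 (1 atm), 10 % Pd/C, EtOAc, rt
Reagents that add atoms: none
Why: Heterogeneous catalytic hydrogenation of the conjugated C6=C7 double bond; ketone, ester and silyl ether are not reduced and no stereocentre is formed.

**Step 13**
Reactants: 16 methyl (4R,5R,9R,10S)-15-[tert-butyl(dimethyl)silyl]oxy-8-oxo-12-nordriman-11-oate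
Product: 17 methyl (4R,5R,9S,10S)-15-[tert-butyl(dimethyl)silyl]oxydrim-8(12)-en-11-oate
Conditions: Zn, CH2Br2, TiCl4 (reagent aged in THF at 5 °C), CH2Cl2, 0 °C → rt
Reagents that add atoms: dibromomethane (BrCBr)
Why: Lombardo–Takai methylenation, whose non-basic zinc–titanium methylene reagent attacks the ketone and not the ester and does not deprotonate C9, so C12 is installed as the exocyclic methylene with the equatorial C9 ester retained.

**Step 14**
Reactants: 17 methyl (4R,5R,9S,10S)-15-[tert-butyl(dimethyl)silyl]oxydrim-8(12)-en-11-oate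
Product: 18 (4R,5R,9S,10S)-15-[tert-butyl(dimethyl)silyl]oxydrim-8(12)-en-11-ol
Conditions: LiAlH4, Et2O, −20 → 0 °C
Reagents that add atoms: none
Why: Hydride reduction of the ester to the C11 alcohol under conditions that neither epimerise C9 nor move the exocyclic double bond.

**Step 15**
Reactants: 18 (4R,5R,9S,10S)-15-[tert-butyl(dimethyl)silyl]oxydrim-8(12)-en-11-ol
Product: 19 (4R,5R,9S,10S)-15-[tert-butyl(dimethyl)silyl]oxydrim-8(12)-en-11-al
Conditions: Dess–Martin periodinane, pyridine, CH2Cl2, 0 °C; used at once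
Reagents that add atoms: none
Why: Buffered Dess–Martin oxidation gives the β,γ-unsaturated aldehyde without acid- or base-induced migration of C8=C12 into conjugation.

**Step 16**
Reactants: 20 (2R,3S)-isocitric acid [(1R,2S)-1-hydroxypropane-1,2,3-tricarboxylic acid]
Product: 21 (2S)-2-[(1R)-1-hydroxy-2-methoxy-2-oxoethyl]butanedioic acid (1′-methyl isocitrate)
Conditions: B(OH)3 (0.2 equiv), MeOH, rt; evaporation
Reagents that add atoms: methanol (CO)
Why: Boric acid-catalysed chemoselective esterification of an α-hydroxy carboxylic acid, in which only the carboxyl next to the hydroxyl is activated as a cyclic borate, so the C1′ carboxyl alone is esterified at a temperature where lactonisation is slow.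

**Step 17**
Reactants: 19 (4R,5R,9S,10S)-15-[tert-butyl(dimethyl)silyl]oxydrim-8(12)-en-11-al; 21 (2S)-2-[(1R)-1-hydroxy-2-methoxy-2-oxoethyl]butanedioic acid
Product: 23 (2S)-2-[(1R)-2-methoxy-2-oxo-1-(TBSO-albicanyloxy)ethyl]butanedioic acid, via tris(trimethylsilyl) derivative 22 (not isolated)
Conditions: 21, N,O-bis(trimethylsilyl)acetamide, CH2Cl2, rt, volatiles removed; then 19, Et3SiH (3 equiv), TMSOTf (0.5 equiv), CH2Cl2, −78 → −40 °C; aqueous work-up at pH 4
Reagents that add atoms: none
Why: Reductive etherification, in which the silyl ether oxygen of 22 adds to the TMSOTf-activated aldehyde and the resulting oxocarbenium ion (possibly after reversible capture by the neighbouring silyl ester as a cyclic acyloxy acetal) is reduced by Et3SiH, forming the C11–O–C1′ ether without touching either isocitrate stereocentre; work-up frees the two carboxylic acids.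

**Step 18**
Reactants: 23 (2S)-2-[(1R)-2-methoxy-2-oxo-1-(TBSO-albicanyloxy)ethyl]butanedioic acid
Product: 24 methyl (2R)-2-[(3S)-2,5-dioxooxolan-3-yl]-2-(TBSO-albicanyloxy)acetate (cyclic anhydride of the central and CH2 carboxyl groups)
Conditions: DCC (1.05 equiv), CH2Cl2, 0 °C → rt; filtration, evaporation; crude anhydride divided into two portions
Reagents that add atoms: none
Why: Carbodiimide dehydration of the 1,2-diacid closes the five-membered succinic anhydride, the only cyclic anhydride this diacid can form; no base is present, so neither C2′ nor the β-alkoxy group is endangered, and the anhydride is freed from the urea by filtration and used without chromatography.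

**Step 19**
Reactants: 24 methyl (2R)-2-[(3S)-2,5-dioxooxolan-3-yl]-2-(TBSO-albicanyloxy)acetate
Product: 25 (2S)-2-[(1R)-2-methoxy-2-oxo-1-(TBSO-albicanyloxy)ethyl]-4-oxo-4-(prop-2-en-1-yloxy)butanoic acid
Conditions: allyl alcohol (10 equiv), CH2Cl2, 40 °C; chromatography
Reagents that add atoms: allyl alcohol (C=CCO)
Why: Base-free alcoholysis of the 2-substituted succinic anhydride should occur at the less hindered CH2–C=O carbonyl, placing the allyl ester on the CH2 carboxyl and leaving the central carboxyl free, without a base that could eliminate the β-alkoxy group; any minor regioisomer would be removed at this stage.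

**Step 20**
Reactants: 24 methyl (2R)-2-[(3S)-2,5-dioxooxolan-3-yl]-2-(TBSO-albicanyloxy)acetate
Product: 26 (2S)-4-methoxy-2-[(1R)-2-methoxy-2-oxo-1-(TBSO-albicanyloxy)ethyl]-4-oxobutanoic acid
Conditions: MeOH (20 equiv), CH2Cl2, 40 °C; chromatography
Reagents that add atoms: methanol (CO)
Why: The same regioselective base-free anhydride alcoholysis as in step 19, now with methanol on the second portion of 24, puts the methyl ester on the CH2 carboxyl as unit A requires and leaves the central carboxyl free.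

**Step 21**
Reactants: 26 (2S)-4-methoxy-2-[(1R)-2-methoxy-2-oxo-1-(TBSO-albicanyloxy)ethyl]-4-oxobutanoic acid
Product: 27 4-methyl 1-prop-2-en-1-yl (2S)-2-[(1R)-2-methoxy-2-oxo-1-(TBSO-albicanyloxy)ethyl]butanedioate
Conditions: allyl bromide, KHCO3, DMF, rt
Reagents that add atoms: allyl bromide (C=CCBr)
Why: Carboxylate O-alkylation (SN2 at the allylic carbon, so hindrance at the carboxyl is irrelevant) under bicarbonate, too weak a base to epimerise C2′ or eliminate the β-alkoxy group.

**Step 22**
Reactants: 27 4-methyl 1-prop-2-en-1-yl (2S)-2-[(1R)-2-methoxy-2-oxo-1-(TBSO-albicanyloxy)ethyl]butanedioate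
Product: 28 4-methyl 1-prop-2-en-1-yl (2S)-2-[(1R)-2-methoxy-2-oxo-1-(HO-albicanyloxy)ethyl]butanedioate
Conditions: HF·pyridine, pyridine, THF, 0 °C → rt
Reagents that add atoms: none
Why: Fluoride-mediated cleavage of the primary silyl ether under buffered conditions that leave esters, ether and the exocyclic alkene intact.

**Step 23**
Reactants: 25 (2S)-2-[(1R)-2-methoxy-2-oxo-1-(TBSO-albicanyloxy)ethyl]-4-oxo-4-(prop-2-en-1-yloxy)butanoic acid; 28 4-methyl 1-prop-2-en-1-yl (2S)-2-[(1R)-2-methoxy-2-oxo-1-(HO-albicanyloxy)ethyl]butanedioate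
Product: 30 dimer silyl ether A–B (C15–O of unit A acylated by the central carboxyl of 25; 15-O-TBS on unit B), via mixed trichlorobenzoic anhydride 29 (not isolated)
Conditions: 25, 2,4,6-trichlorobenzoyl chloride, Et3N, toluene, 0 °C → rt; then 28, DMAP, rt
Reagents that add atoms: none
Why: Yamaguchi esterification, in which the mixed anhydride of the central carboxyl acylates the neopentyl C15 hydroxyl under DMAP catalysis; the CH2 carboxyl is blocked as its allyl ester, so only the central carboxyl can react.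

**Step 24**
Reactants: 30 dimer silyl ether A–B
Product: 31 dimer alcohol A–B (unit B C15–OH free)
Conditions: HF·pyridine, pyridine, THF, 0 °C → rt
Reagents that add atoms: none
Why: Fluoride-mediated cleavage of the only silyl ether, to which allyl esters, methyl esters and the new C15 ester are inert.

**Step 25**
Reactants: 25 (2S)-2-[(1R)-2-methoxy-2-oxo-1-(TBSO-albicanyloxy)ethyl]-4-oxo-4-(prop-2-en-1-yloxy)butanoic acid; 31 dimer alcohol A–B
Product: 33 trimer silyl ether triallyl ester A–B–C (15-O-TBS on unit C), via mixed methylnitrobenzoic anhydride 32 (not isolated)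
Conditions: 25 (1.2 equiv), 31, 2-methyl-6-nitrobenzoic anhydride (1.3 equiv), DMAP (0.2 equiv), Et3N (3 equiv), CH2Cl2, rt
Reagents that add atoms: none
Why: Shiina esterification, in which 2-methyl-6-nitrobenzoic anhydride turns the central carboxyl of 25 in the flask into a mixed anhydride whose aroyl carbonyl is blocked by its two ortho substituents, so DMAP transfers only the isocitrate acyl group to the neopentyl C15 hydroxyl of unit B; this one-pot room-temperature protocol needs no separate activation stage in the presence of the ester-rich dimer and completes the chain A–B–C.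

**Step 26**
Reactants: 33 trimer silyl ether triallyl ester A–B–C
Product: 34 trimer triallyl ester A–B–C (unit C C15–OH free)
Conditions: HF·pyridine, pyridine, THF, 0 °C → rt
Reagents that add atoms: none
Why: Fluoride-mediated desilylation frees the C15 hydroxyl of unit C under the conditions already used in steps 22 and 24.

**Step 27**
Reactants: 34 trimer triallyl ester A–B–C
Product: 35 target
Conditions: Pd(PPh3)4 (5 mol %), morpholine (10 equiv), THF, rt; work-up at pH 3
Reagents that add atoms: none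
Why: Tsuji–Trost deallylation, in which the three allyl esters are transferred to morpholine through π-allyl palladium complexes under neutral conditions that spare the methyl esters, the two C15 esters, the ethers and the 1,1-disubstituted alkenes.

**Compound list**
1 | dimethyl methylmalonate | COC(=O)C(C)C(=O)OC | starting material
2 | 2-(3-chloropropyl)-2-methyl-1,3-dioxolane | CC1(CCCCl)OCCO1 | starting material
3 | dimethyl 2-methyl-2-[3-(2-methyl-1,3-dioxolan-2-yl)propyl]propanedioate | COC(=O)C(C)(CCCC1(C)OCCO1)C(=O)OC | intermediate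
4 | (2R)-2-(methoxycarbonyl)-2-methyl-5-(2-methyl-1,3-dioxolan-2-yl)pentanoic acid | CC1(CCC[C@](C)(C(=O)O)C(=O)OC)OCCO1 | intermediate
5 | methyl (2R)-2-(hydroxymethyl)-2-methyl-5-(2-methyl-1,3-dioxolan-2-yl)pentanoate | CC1(CCC[C@](C)(CO)C(=O)OC)OCCO1 | intermediate
6 | methyl (2R)-2-formyl-2-methyl-5-(2-methyl-1,3-dioxolan-2-yl)pentanoate | CC1(CCC[C@](C)(C=O)C(=O)OC)OCCO1 | intermediate
7 | diethyl allylphosphonate | C=CCP(=O)(OCC)OCC | starting material
8 | methyl (2R,3E)-2-methyl-2-[3-(2-methyl-1,3-dioxolan-2-yl)propyl]hexa-3,5-dienoate | CC1(CCC[C@](C)(/C=C/C=C)C(=O)OC)OCCO1 | intermediate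
9 | (2R,3E)-2-methyl-2-[3-(2-methyl-1,3-dioxolan-2-yl)propyl]hexa-3,5-dien-1-ol | CC1(CCC[C@](C)(/C=C/C=C)CO)OCCO1 | intermediate
10 | tert-butyl(dimethyl){[(2R,3E)-2-methyl-2-[3-(2-methyl-1,3-dioxolan-2-yl)propyl]hexa-3,5-dien-1-yl]oxy}silane | CC1(CCC[C@](C)(/C=C/C=C)CO[Si](C)(C)C(C)(C)C)OCCO1 | intermediate
11 | (6R,7E)-6-{[tert-butyl(dimethyl)silyl]oxymethyl}-6-methyldeca-7,9-dien-2-one | CC(=O)CCC[C@](C)(/C=C/C=C)CO[Si](C)(C)C(C)(C)C | intermediate
12 | trimethyl phosphonoacetate | COC(=O)CP(=O)(OC)OC | starting material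
13 | methyl (2E,7R,8E)-7-{[tert-butyl(dimethyl)silyl]oxymethyl}-3,7-dimethylundeca-2,8,10-trienoate | COC(=O)/C=C(\C)CCC[C@@](C)(CO[Si](C)(C)C(C)(C)C)/C=C/C=C | intermediate
14 | methyl (4R,5R,9S,10S)-15-[tert-butyl(dimethyl)silyl]oxy-12-nordrim-6-en-11-oate | C1C=C[C@H]2[C@](C)(CO[Si](C)(C)C(C)(C)C)CCC[C@]2(C)[C@H]1C(=O)OC | intermediate
15 | methyl (4R,5R,9R,10S)-15-[tert-butyl(dimethyl)silyl]oxy-8-oxo-12-nordrim-6-en-11-oate | O=C1C=C[C@H]2[C@](C)(CO[Si](C)(C)C(C)(C)C)CCC[C@]2(C)[C@H]1C(=O)OC | intermediate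
16 | methyl (4R,5R,9R,10S)-15-[tert-butyl(dimethyl)silyl]oxy-8-oxo-12-nordriman-11-oate | O=C1CC[C@H]2[C@](C)(CO[Si](C)(C)C(C)(C)C)CCC[C@]2(C)[C@H]1C(=O)OC | intermediate
17 | methyl (4R,5R,9S,10S)-15-[tert-butyl(dimethyl)silyl]oxydrim-8(12)-en-11-oate | C=C1CC[C@H]2[C@](C)(CO[Si](C)(C)C(C)(C)C)CCC[C@]2(C)[C@H]1C(=O)OC | intermediate
18 | (4R,5R,9S,10S)-15-[tert-butyl(dimethyl)silyl]oxydrim-8(12)-en-11-ol | C=C1CC[C@H]2[C@](C)(CO[Si](C)(C)C(C)(C)C)CCC[C@]2(C)[C@H]1CO | intermediate
19 | (4R,5R,9S,10S)-15-[tert-butyl(dimethyl)silyl]oxydrim-8(12)-en-11-al | C=C1CC[C@H]2[C@](C)(CO[Si](C)(C)C(C)(C)C)CCC[C@]2(C)[C@H]1C=O | intermediate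
20 | (2R,3S)-isocitric acid [(1R,2S)-1-hydroxypropane-1,2,3-tricarboxylic acid] | O[C@@H](C(=O)O)[C@H](CC(=O)O)C(=O)O | starting material
21 | (2S)-2-[(1R)-1-hydroxy-2-methoxy-2-oxoethyl]butanedioic acid | O[C@@H](C(=O)OC)[C@H](CC(=O)O)C(=O)O | intermediate
22 | bis(trimethylsilyl) (2S)-2-[(1R)-2-methoxy-2-oxo-1-(trimethylsilyloxy)ethyl]butanedioate | C[Si](C)(C)O[C@@H](C(=O)OC)[C@H](CC(=O)O[Si](C)(C)C)C(=O)O[Si](C)(C)C | intermediate
23 | (2S)-2-[(1R)-2-methoxy-2-oxo-1-(TBSO-albicanyloxy)ethyl]butanedioic acid | C=C1CC[C@H]2[C@](C)(CO[Si](C)(C)C(C)(C)C)CCC[C@]2(C)[C@H]1CO[C@@H](C(=O)OC)[C@H](CC(=O)O)C(=O)O | intermediate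
24 | methyl (2R)-2-[(3S)-2,5-dioxooxolan-3-yl]-2-(TBSO-albicanyloxy)acetate | C=C1CC[C@H]2[C@](C)(CO[Si](C)(C)C(C)(C)C)CCC[C@]2(C)[C@H]1CO[C@@H](C(=O)OC)[C@H](CC(=O)O3)C3=O | intermediate
25 | (2S)-2-[(1R)-2-methoxy-2-oxo-1-(TBSO-albicanyloxy)ethyl]-4-oxo-4-(prop-2-en-1-yloxy)butanoic acid | C=C1CC[C@H]2[C@](C)(CO[Si](C)(C)C(C)(C)C)CCC[C@]2(C)[C@H]1CO[C@@H](C(=O)OC)[C@H](CC(=O)OCC=C)C(=O)O | intermediate
26 | (2S)-4-methoxy-2-[(1R)-2-methoxy-2-oxo-1-(TBSO-albicanyloxy)ethyl]-4-oxobutanoic acid | C=C1CC[C@H]2[C@](C)(CO[Si](C)(C)C(C)(C)C)CCC[C@]2(C)[C@H]1CO[C@@H](C(=O)OC)[C@H](CC(=O)OC)C(=O)O | intermediate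
27 | 4-methyl 1-prop-2-en-1-yl (2S)-2-[(1R)-2-methoxy-2-oxo-1-(TBSO-albicanyloxy)ethyl]butanedioate | C=C1CC[C@H]2[C@](C)(CO[Si](C)(C)C(C)(C)C)CCC[C@]2(C)[C@H]1CO[C@@H](C(=O)OC)[C@H](CC(=O)OC)C(=O)OCC=C | intermediate
28 | 4-methyl 1-prop-2-en-1-yl (2S)-2-[(1R)-2-methoxy-2-oxo-1-(HO-albicanyloxy)ethyl]butanedioate | C=C1CC[C@H]2[C@](C)(CO)CCC[C@]2(C)[C@H]1CO[C@@H](C(=O)OC)[C@H](CC(=O)OC)C(=O)OCC=C | intermediate
29 | mixed anhydride of 25 (central carboxyl) with 2,4,6-trichlorobenzoic acid | C=C1CC[C@H]2[C@](C)(CO[Si](C)(C)C(C)(C)C)CCC[C@]2(C)[C@H]1CO[C@@H](C(=O)OC)[C@H](CC(=O)OCC=C)C(=O)OC(=O)c1c(Cl)cc(Cl)cc1Cl | intermediate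
30 | dimer silyl ether A–B: unit A (isocitrate with 1′-CO2Me, CH2CO2Me, central CO2-allyl) esterified at C15–O by the central carboxyl of the unit B isocitrate (1′-CO2Me, CH2CO2-allyl); unit B 15-O-TBS | C=C1CC[C@H]2[C@](C)(COC(=O)[C@@H](CC(=O)OCC=C)[C@@H](OC[C@H]3C(=C)CC[C@H]4[C@](C)(CO[Si](C)(C)C(C)(C)C)CCC[C@]34C)C(=O)OC)CCC[C@]2(C)[C@H]1CO[C@@H](C(=O)OC)[C@H](CC(=O)OC)C(=O)OCC=C | intermediate
31 | dimer alcohol A–B: as 30 with unit B C15–OH free | C=C1CC[C@H]2[C@](C)(COC(=O)[C@@H](CC(=O)OCC=C)[C@@H](OC[C@H]3C(=C)CC[C@H]4[C@](C)(CO)CCC[C@]34C)C(=O)OC)CCC[C@]2(C)[C@H]1CO[C@@H](C(=O)OC)[C@H](CC(=O)OC)C(=O)OCC=C | intermediate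
32 | mixed anhydride of 25 (central carboxyl) with 2-methyl-6-nitrobenzoic acid | C=C1CC[C@H]2[C@](C)(CO[Si](C)(C)C(C)(C)C)CCC[C@]2(C)[C@H]1CO[C@@H](C(=O)OC)[C@H](CC(=O)OCC=C)C(=O)OC(=O)c1c(C)cccc1[N+](=O)[O-] | intermediate
33 | trimer silyl ether triallyl ester A–B–C: 31 esterified at unit B C15–O by the central carboxyl of a second 25; unit C 15-O-TBS | C=C1CC[C@H]2[C@](C)(COC(=O)[C@@H](CC(=O)OCC=C)[C@@H](OC[C@H]3C(=C)CC[C@H]4[C@](C)(COC(=O)[C@@H](CC(=O)OCC=C)[C@@H](OC[C@H]5C(=C)CC[C@H]6[C@](C)(CO[Si](C)(C)C(C)(C)C)CCC[C@]56C)C(=O)OC)CCC[C@]34C)C(=O)OC)CCC[C@]2(C)[C@H]1CO[C@@H](C(=O)OC)[C@H](CC(=O)OC)C(=O)OCC=C | intermediate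
34 | trimer triallyl ester A–B–C: as 33 with unit C C15–OH free | C=C1CC[C@H]2[C@](C)(COC(=O)[C@@H](CC(=O)OCC=C)[C@@H](OC[C@H]3C(=C)CC[C@H]4[C@](C)(COC(=O)[C@@H](CC(=O)OCC=C)[C@@H](OC[C@H]5C(=C)CC[C@H]6[C@](C)(CO)CCC[C@]56C)C(=O)OC)CCC[C@]34C)C(=O)OC)CCC[C@]2(C)[C@H]1CO[C@@H](C(=O)OC)[C@H](CC(=O)OC)C(=O)OCC=C | intermediate
35 | target | C=C1CC[C@H]2[C@](C)(COC(=O)[C@@H](CC(=O)O)[C@@H](OC[C@H]3C(=C)CC[C@H]4[C@](C)(COC(=O)[C@@H](CC(=O)O)[C@@H](OC[C@H]5C(=C)CC[C@H]6[C@](C)(CO)CCC[C@]56C)C(=O)OC)CCC[C@]34C)C(=O)OC)CCC[C@]2(C)[C@H]1CO[C@@H](C(=O)OC)[C@H](CC(=O)OC)C(=O)O | target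

**Step count.** Total: 27 steps. Longest linear sequence: 25 steps (steps 1–15, 17, 18, 20–27); steps 16 and 19 are branches.

**Steps most likely to fail**

Step 10. What may go wrong: the C4 centre may not discriminate well enough between the two faces of the diene, because its methyl and silyloxymethyl groups differ little in size, so that the diastereomeric trans-octalin forms alongside 14; the β,β-disubstituted enoate may also cyclise sluggishly. Fallback, reagent control by a covalently bound auxiliary: setting out from 13, saponification (LiOH, THF/MeOH/H2O) would give the trienoic acid F1. Its pivaloyl mixed anhydride (PivCl, Et3N, THF, −20 °C) would acylate (S)-4-benzyl-1,3-oxazolidin-2-one in the presence of LiCl to give the trienoyl imide F2. Me2AlCl (1.5 equiv, CH2Cl2, −30 → 0 °C) would chelate both imide carbonyls, giving a more electrophilic s-cis dienophile shielded on one face by the benzyl group, so the same two bonds form in the endo mode on the face that leads to the (9S,10S) imide adduct F3. LiOOH (THF/H2O, 0 °C) would cleave the auxiliary to the octalin acid F4, and TMSCHN2 (MeOH/toluene) would return the route at 14.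

Step 17. What may go wrong: no C–O bond may form between the hindered aldehyde and the poorly nucleophilic α-silyloxy ester, or the acid may move the C8=C12 double bond into conjugation with the aldehyde before reduction. Fallback, acetalisation and reduction as separate operations: setting out from 19 and 22 (made from 21 as in the route), catalytic TMSOTf in CH2Cl2 at −78 °C without silane would let the central silyl ester capture the hemiacetal intramolecularly, giving the 2-substituted 1,3-dioxan-4-one F5, isolated after aqueous work-up. Reductive ring opening with Et3SiH/TiCl4 in CH2Cl2 at −78 °C would cleave the acetal C–O(acyl) bond and deliver hydride to C11, returning the route at 23.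

Step 13. What may go wrong: enolisation or titanium chelation of the β-keto ester may leave the ketone unmethylenated, or the new double bond may move into conjugation with the ester. Fallback, removal of the ester before olefination: setting out from 16, mild ketalisation (1,2-bis(trimethylsilyloxy)ethane, TMSOTf cat., CH2Cl2, −78 °C) would give the dioxolane ester F6. LiAlH4 (Et2O, 0 °C) would reduce it to the ketal alcohol F7, and PPTS in wet acetone would free the β-hydroxy ketone F8. Wittig methylenation with excess Ph3P=CH2 in THF, in which the alkoxide formed first guards against β-elimination, would give 18 directly, where the route is rejoined.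

**Further compounds**
F1 | step 10 | (2E,7R,8E)-7-{[tert-butyl(dimethyl)silyl]oxymethyl}-3,7-dimethylundeca-2,8,10-trienoic acid | OC(=O)/C=C(\C)CCC[C@@](C)(CO[Si](C)(C)C(C)(C)C)/C=C/C=C
F2 | step 10 | (4S)-4-benzyl-3-[(2E,7R,8E)-7-{[tert-butyl(dimethyl)silyl]oxymethyl}-3,7-dimethylundeca-2,8,10-trienoyl]-1,3-oxazolidin-2-one | O=C(/C=C(\C)CCC[C@@](C)(CO[Si](C)(C)C(C)(C)C)/C=C/C=C)N1[C@@H](Cc2ccccc2)COC1=O
F3 | step 10 | (4S)-4-benzyl-3-{(4R,5R,9S,10S)-15-[tert-butyl(dimethyl)silyl]oxy-12-nordrim-6-en-11-oyl}-1,3-oxazolidin-2-one | C1C=C[C@H]2[C@](C)(CO[Si](C)(C)C(C)(C)C)CCC[C@]2(C)[C@H]1C(=O)N3[C@@H](Cc4ccccc4)COC3=O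
F4 | step 10 | (4R,5R,9S,10S)-15-[tert-butyl(dimethyl)silyl]oxy-12-nordrim-6-en-11-oic acid | C1C=C[C@H]2[C@](C)(CO[Si](C)(C)C(C)(C)C)CCC[C@]2(C)[C@H]1C(=O)O
F5 | step 17 | 2-[(5S,6R)-6-(methoxycarbonyl)-4-oxo-2-{(4R,5R,9S,10S)-15-[tert-butyl(dimethyl)silyl]oxy-11-nordrim-8(12)-en-9-yl}-1,3-dioxan-5-yl]acetic acid (acetal carbon = C11) | C=C1CC[C@H]2[C@](C)(CO[Si](C)(C)C(C)(C)C)CCC[C@]2(C)[C@H]1C3O[C@@H](C(=O)OC)[C@H](CC(=O)O)C(=O)O3
F6 | step 13 | methyl (4R,5R,9R,10S)-15-[tert-butyl(dimethyl)silyl]oxy-8,8-(ethylenedioxy)-12-nordriman-11-oate | O3CCOC13CC[C@H]2[C@](C)(CO[Si](C)(C)C(C)(C)C)CCC[C@]2(C)[C@H]1C(=O)OC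
F7 | step 13 | (4R,5R,9S,10S)-15-[tert-butyl(dimethyl)silyl]oxy-8,8-(ethylenedioxy)-12-nordriman-11-ol | O3CCOC13CC[C@H]2[C@](C)(CO[Si](C)(C)C(C)(C)C)CCC[C@]2(C)[C@H]1CO
F8 | step 13 | (4R,5R,9S,10S)-15-[tert-butyl(dimethyl)silyl]oxy-11-hydroxy-12-nordriman-8-one | O=C1CC[C@H]2[C@](C)(CO[Si](C)(C)C(C)(C)C)CCC[C@]2(C)[C@H]1CO
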